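Count time in reagent-minutes: one minute at one equivalent of reagent on the starting material charged. Each listed step that makes product holds one reagent, so while reagent stays near its charge, and if the parking of product as idle adduct keeps pace, runs with this starting charge should follow this one clock.

common to all: starting material 0.20 M
- autumn: reagent 0.27 M; run made earlier
- midnight: reagent 0.60 M; run made earlier
- flask: reagent 0.400 M; time 2.5 min

| run | time / min | product / % | starting material / % |
|---|---|---|---|
| autumn | 0.250 | 0.2 | 99.5 |
| autumn | 0.833 | 2.3 | 95.8 |
| autumn | 1.33 | 2.0 | 93.6 |
| autumn | 2.00 | 4.9 | 92.6 |
| autumn | 3.00 | 5.2 | 85.3 |
| midnight | 0.250 | 1.4 | 98.1 |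
| midnight | 0.417 | 0.1 | 95.4 |
| midnight | 0.833 | 5.2 | 92.0 |
| midnight | 1.50 | 8.8 | 83.0 |
| midnight | 3.00 | 24.2 | 54.3 |

(scatter of a reading: 1 percentage point)

- percentages count the starting material that a species holds: one idle adduct counts as two
- product is meant together with its idle adduct
- the numbers in the tables scatter with a standard deviation of 1 percentage point
- steps under discussion: starting material + reagent + product -> 2 product; starting material + reagent -> product; starting material + product <-> idle adduct
- in an amount of product, one idle adduct counts as one product
- the reaction counts as stopped when no species that holds the starting material changes by six tenths of a point or more over the second half of the time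

- the state of affairs at 2.5 min: stopped, and by what, or still going (all of the starting material has reacted / the reagent has run out first / it is still moving)
- the product standing at 2.5 min, as a percentage of the starting material charged

First ask where the flask ends. In the asked flask starting material is the limiting reagent, so full conversion leaves 50.0% of the reagent charge. Then ask how far along it is. At 2.5 min the asked flask stands at 5.00 min, its reagent clock, equivalents of reagent times minutes.

Test the clock on the runs. Autumn at 2.00 min reads clock 2.70 min and midnight at 0.833 min reads 2.50 min, and their starting material stands at 92.6% and 92.0%, within the scatter of 1 percentage point.

Now read the flask off. Autumn at clock 4.05 min and midnight at 4.50 min show product 5.2% and 8.8%. Take their mean, 7.00% at clock 4.28 min, and draw the chord to midnight's 24.2% at clock 9.00 min. My reckoning at the flask's clock is 9.64% product, which costs 4.82% of the reagent charge. Midnight's starting material falls from 92.0% at half the flask's clock to 83.0% at clock 4.50 min, so I call the flask still moving.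

The forecast says "it is still moving" with 12% product, between 9.5% and 15%, holding that "the autocatalytic step is real", and its figure is higher than mine.

The flask gives "it is still moving" with 9.48% product, 81.4% starting material and 95.3% of its reagent charge.

    starting material + reagent + product → 2 product (k = 2.40 M⁻² s⁻¹)
    starting material + reagent → product (k = 0.00110 M⁻¹ s⁻¹)
    starting material + product ⇌ idle adduct, settled at all times (K = 160 M⁻¹)

At clock 5.00 min the chord read 9.64% and the flask stands at 9.48%. Run the same clock on the neighbour flask with 0.68 M of reagent, read at 2.50 min. Its clock is 8.50 min, less than midnight's 9.00 min, so expect somewhat less than midnight's 24.2% product; the chord gives 22.4%. The neighbour flask stands at 21.4% product and 58.4% starting material, with 94% of its reagent charge left.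

The data are calculated with made-up constants; the scatter is artificial.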